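Readings and results stem from a simulated flask with constants of no real substance, noise included.

A small charge of substrate, the 0.031 M of the teal run, gives a target reading of 12.2 % of that charge at 15.0 h. I take the settings that could move the outcome in turn.

| flask | substrate | coupling partner | remark | time |
|---|---|---|---|---|
| teal | 0.031 M | 0.090 M | run made earlier |  |
| blue | 0.060 M | 0.090 M | run made earlier |  |
| red | 0.13 M | 0.090 M | run made earlier |  |
| spring | 0.030 M | 0.0900 M |  | 30 h |
| dawn | 0.050 M | 0.0900 M |  | 30 h |
| winter | 0.080 M | 0.0900 M |  | 30 h |
| noon | 0.12 M | 0.0900 M |  | 30 h |

| run | time / h | target / % |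
|---|---|---|
| teal | 1.33 | 0.8 |
| teal | 4.00 | 3.2 |
| teal | 8.00 | 5.5 |
| teal | 10.0 | 8.0 |
| teal | 15.0 | 12.2 |
| blue | 1.33 | 0.3 |
| blue | 2.50 | 1.4 |
| blue | 4.00 | 2.6 |
| blue | 8.00 | 4.9 |
| blue | 15.0 | 9.9 |
| red | 3.00 | 0.8 |
| red | 6.00 | 2.6 |
| red | 10.0 | 2.7 |
| red | 12.0 | 3.2 |
| red | 15.0 | 3.9 |

(scatter of a reading: 0.5 percentage points)

- a reading or a percentage of target counts all its forms, free or not
- the concentration of target that is asked is that of its free form alone
- "hardly changes" means that all values lie within two and a half points (for a concentration: within two and a half percent of the largest)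

- [target] (only what is free in solution) at the end for spring, dawn, winter, noon, in this order
- how that number moves from the first to the last of them (falls all the way / rises all the way / rises, then falls / falls, then rises / hardly changes)

Substrate charge comes first. By hand, more substrate at equal percentage gives proportionally more target, but the percentage at 15.0 h falls to 9.9 % in the blue run and 3.9 % in the red run. So I compare the mean rate: target as a concentration at the last reading, divided by the time of that reading. With 2.52 × 10⁻⁴ M h⁻¹ for teal, 3.96 × 10⁻⁴ M h⁻¹ for blue and 3.38 × 10⁻⁴ M h⁻¹ for red, the blue reading is higher than teal and higher than red. These are readings and carry their scatter of 0.5 percentage points.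

Time comes next. By hand, a steady mean rate makes target grow in step with time. In the teal run the mean at 4.00 h is 2.48 × 10⁻⁴ M h⁻¹, close to the later value, so over those readings the mean can stand in for the teal curve. The asked time is twice the last reading, however, so the line is an extrapolation.

The coupling partner is 0.090 M in each run, so the readings show no effect of changing it. By hand, its excess shrinks as substrate grows, and noon charges more substrate than partner.

My line carries the teal mean rate to 30 h for spring, giving 0.00756 M, and the red mean rate to the same time for noon, giving 0.0101 M; each comes from a neighbouring charge and counts target in all its forms. The forecast gives 0.0066 M, 0.0094 M, 0.0107 M and 0.0102 M, with the shape "rises, then falls", reasoning that “Absolute rate therefore rises and then falls with substrate”. For spring it stands lower than my line.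

The flasks give 0.00623 M, 0.00915 M, 0.0104 M and 0.00839 M, and the shape is "rises, then falls".

    substrate → intermediate B (k = 0.640 h⁻¹)
    coupling partner + intermediate B → intermediate C (k = 0.970 M⁻¹ h⁻¹)
    substrate + target ⇌ idle adduct, settled at all times (K = 24.0 M⁻¹)
    substrate + coupling partner → intermediate A (k = 15.0 M⁻¹ h⁻¹)
    coupling partner + intermediate B → target (k = 0.390 M⁻¹ h⁻¹)
    coupling partner + intermediate A → side product (k = 1.50 M⁻¹ h⁻¹)
    intermediate C → target (k = 0.0410 h⁻¹)

Free target in spring ends at 0.824 of its line and in noon, on the line from the red run, at 0.831, with mean rates over 30 h of 2.08 × 10⁻⁴ M h⁻¹ and 2.80 × 10⁻⁴ M h⁻¹. In spring, the half-life of substrate by its turning into intermediate B alone is 1.1 h, shorter than the 7.9 h of intermediate B by its turning into intermediate C alone, with coupling partner as charged. At 30.0 h spring holds 0 % substrate, the limiting reagent, with intermediate B at 4.43 %, intermediate C at 9.92 % and target at 20.8 %.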